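## Structural features

Asterelin A (C28H22O4) is an 18-membered macrocyclic bis(bibenzyl) with no stereocentre, so no two stereocentres stand next to each other and nothing has to be controlled in space. Three aromatic units make up the macrocycle: a dibenzofuran (ring A with the phenol, ring B, and the furan between them), a para-phenylene (ring D) and a 1,3,4-trisubstituted catechol ring (ring C). C1 of the dibenzofuran is tied by a CH2CH2 bridge to ring D; the oxygen of ring D is bound as a diaryl ether to C3 of ring C, next to the free hydroxyl at C4; C1 of ring C returns through a second CH2CH2 bridge to C7 of the dibenzofuran. The fragile parts are the two phenols (the one on ring C is an oxidisable catechol mono-aryl ether), which are therefore carried as methyl ethers to the last step, and the macrocycle, whose closure competes with oligomerisation. The real difficulty lies in ring A: C1, C9b and C4a are three neighbouring carbons carrying the bridge carbon, the biaryl bond and the furan oxygen. C1 is meta to both oxygens of ring A and sits in the bay region facing C9–H, so no electrophilic substitution can bring carbon to it. The key step exploits this pattern: an iodide on the future C9b, flanked by an oxygen substituent on C4a and a free C–H on C1, is the substrate type of the Catellani reaction, which alkylates the free ortho carbon (C1–CH2) and arylates the ipso carbon (C9b–C9a) in one operation. A fluorine on the future C5a and a chlorine on the future C7 pass through that step and later serve furan closure and macrocyclisation.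

## Logic of the disconnections

**15 to 14.** Forward, the two O–CH3 bonds (at C3 of ring A and C4 of ring C) are cut last. The reason is that free phenols, above all the catechol-type one on ring C, would interfere with the copper and palladium steps and oxidise easily. The gain is a robust macrocycle 14 that carries no acidic hydrogen through the metal-mediated steps. The demand is a dealkylation that attacks only sp3 O–C bonds and spares the diaryl ether and the furan.

**14 to 12 by way of 13.** The macrocycle is opened at the C7–CH2 bond of the bridge between ring B and ring C. C7 has carried chlorine since 6, and the sp3 partner can be generated from a terminal olefin through 13, so the bridge arrives saturated and no redox adjustment follows. The gain is the open-chain 12 with every atom of the target in place. The demand is that ring closure outruns intermolecular coupling (slow addition, high dilution) and that the catalyst activates an aryl chloride.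

**12 to 11, and 11 to 9 plus 10.** The C=CH2 bond is traced to the aldehyde of 11, and the diaryl ether bond at C3 of ring C is cut. The ether bond divides the molecule into the dibenzofuran half 9 and the purchasable ring C piece 10, whose bromine ortho to methoxy encodes the catechol pattern. The aldehyde is a safer passenger than a styrene through the hot copper step. The gain is a fragment 9 with a single phenol. The demand is a copper coupling at a hindered ortho-methoxy bromide that leaves the chlorine at C7 and the aldehyde untouched.

**9 to 8, and 8 to 7.** The furan O–C5a bond is cut, then the two acetal O–C bonds. O–C5a is the one furan bond that can be made by substitution, with the oxygen already on ring A and a fluoride on ring B. The gain is that the tricycle becomes the biaryl 8, and 8 comes from 7 in one acid step because both phenols are masked alike. The demand is that only the phenoxide next to the biaryl bond displaces fluoride (secured by geometry), that the unactivated fluoride reacts on heating, and that the chlorine stays.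

**7 to 3 plus 5 plus 6.** The C1–CH2 and C9b–C9a bonds are cut together. They sit at the ortho and ipso carbons of an aryl iodide, the pair that palladium/norbornene catalysis functionalises in one pot, and C1 cannot be reached in another direct way. The gain is the largest of the route: 7 falls into three simple benzene derivatives of similar size. The demands are several:
- alkylation must precede arylation;
- 3 must offer exactly one free ortho C–H;
- 5 must not be lost by elimination;
- the halogens of 6 must be inert to the catalyst;
- the ortho oxygen substituent of 3 must offer the palladium no C–H to attack, which is why an acetal is used there.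

**3 to 2 to 1, and 5 to 4.** The acetal O–C bonds and the C–I bond are cut. These are functional-group operations on purchasable phenols. The gain is that 1, 4, 6 and 10 are all bought. The demand is iodination ortho to the hydroxyl and para to the methoxy group of 1, and a protection of 4 that does not disturb the primary bromide.

## Other disconnections considered

**Alternative 1:** The cut is the diaryl ether bond between the oxygen of ring D and C3 of ring C, made as the ring-closing bond.
- Forward step: the open-chain bis(dihalophenol) A2 (ring D a 2,6-dichlorophenol, ring C a 2,6-dibromophenol) would be electrolysed at constant current in methanol. The more easily oxidised dibromophenol is attacked at a bromine-bearing ortho carbon by the oxygen of the dichlorophenol. Reduction of the resulting bromodienone with zinc and acetic acid in the work-up would deliver the macrocycle A1, still carrying one bromine, two chlorines and the C3 methyl ether.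
- In its favour: the ether forms at room temperature without a transition metal, ortho to a hydroxyl that never needs protection, and the halogens block the C–C couplings that usually accompany phenol oxidation.
- Against it here: A2 already contains the whole dibenzofuran with both bridges, so the crowded ring A is left unsolved by this step. Four halogens must be introduced and three removed by hydrogenolysis afterwards, followed by demethylation. The electron-rich methoxydibenzofuran is itself oxidisable at the anode.
- Comparison: in structure, the ring is closed at C–O instead of C–C. In mechanism, the closure is at least the equal of the chosen palladium closure, and it is the better one in needing no protecting group on the ring C hydroxyl. In step economy it is the weaker plan, since halogenation, dehalogenation and a separate construction of ring A are added.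

**Alternative 2:** The cut goes through ring A itself: C9b–C1 and C4–C4a are disconnected, so that ring A stems from a cyclohexane-1,3-dione.
- Forward step: with t-BuOK the enolate of the arylacetate A4 would add to the β-carbon of the enone A5. The methyl ketone enolate then closes onto the ester in a Claisen condensation to give the trans-dione A3. Oxidative aromatisation would give the resorcinol, whose hydroxyl next to the aryl group closes the furan by displacing fluoride.
- In its favour: cheap base chemistry without a transition metal, and a ring A substitution pattern fixed by the annulation itself. Because no palladium is involved, ring B can carry bromine, a better handle for the later alkyl coupling than the chlorine of the chosen plan; on this point the alternative is superior.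
- Against it here: ring A is made saturated and must be dehydrogenated, a step that is often capricious for 4,5-disubstituted diones. The two stereocentres of A3 are made only to be destroyed. A5 needs several steps. After furan closure the C3 hydroxyl is free and must be protected before the Ullmann step.
- Comparison: in structure it reaches the same dibenzofuran, and in regiochemical certainty it is the equal of the chosen plan. In mechanism it trades one catalytic domino step for annulation, aromatisation and protection. In step economy that costs about three more operations.

**Alternative 3:** The cut removes ring A and the furan together: C9b–C4a, C4–C3 and C2–C1 are disconnected to the diyne A7 (an aryl ethynyl ether with an ortho arylalkyne that already carries the ring D chain) and the ethynylboronate A8.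
- Forward step: a cationic monovalent rhodium catalyst, [Rh(cod)2]BF4 with BINAP, would form a rhodacyclopentadiene from the two tethered alkynes, insert A8 and eliminate reductively to the boryl dibenzofuran A6. Oxidation of the C–B bond would then give the C3 hydroxyl.
- In its favour: two rings (furan and ring A) in one step against none in the Catellani reaction, which makes it the better plan on that count; full atom economy; no fluorine needed on ring B.
- Against it here: A7 contains an acid- and water-sensitive aryl ethynyl ether that needs a multi-step preparation with strong base. The orientation of A8 in the insertion (boron at C3 and not C2) rests only on a steric difference between the two ends of the rhodacycle. The catalyst system is costly.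
- Comparison: in structure it gives the same 1,3,7-trisubstituted dibenzofuran. In mechanism its regiochemistry is less firmly anchored than that of the Catellani reaction, where a single ortho C–H leaves no choice. In step economy the two plans are about equal up to the dibenzofuran, since what the cycloaddition saves is spent on A7.

Key step: step 4

Remark on the chemistry: atom-by-atom mapping of the key-step precursors and product onto the target shows their connectivity to be right (iodine on the future C9b, free ortho C–H at C1, fluorine on C5a, chlorine on C7), so no structure is corrected; only the masking is redesigned, both phenol oxygens being carried as methoxymethyl (MOM) ethers, because a benzyl ether ortho to the arylpalladium centre invites cyclisation onto its phenyl ring and benzyl hydrogenolysis would endanger the C–Cl bond.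

## Route

Step 1
Reactants: 1 3-methoxyphenol
Product: 2 2-iodo-5-methoxyphenol
Conditions: I2, NaHCO3, THF/H2O, 0 °C to rt
Reagents that add atoms: iodine, II
Why: Electrophilic aromatic iodination of the phenol; the carbon ortho to the hydroxyl and para to the methoxy group is activated by both oxygens and, unlike the carbon between them, unhindered, and the mild bicarbonate conditions favour this ortho isomer; the minor isomer iodinated para to the hydroxyl should be separable by chromatography.

Step 2
Reactants: 2 2-iodo-5-methoxyphenol
Product: 3 1-iodo-4-methoxy-2-(methoxymethoxy)benzene
Conditions: MOMCl, iPr2NEt, CH2Cl2, 0 °C to rt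
Reagents that add atoms: chloromethyl methyl ether, COCCl
Why: O-alkylation of the phenol with an α-chloro ether gives the MOM acetal, which is inert to carbonate and palladium, supplies the ortho substituent that the Catellani reaction needs and has no aryl C–H that the arylpalladium centre could attack.

Step 3
Reactants: 4 4-(2-bromoethyl)phenol
Product: 5 1-(2-bromoethyl)-4-(methoxymethoxy)benzene
Conditions: MOMCl, iPr2NEt, CH2Cl2, 0 °C to rt
Reagents that add atoms: chloromethyl methyl ether, COCCl
Why: The same acetal formation under a hindered amine base that is too weak and too bulky to displace or eliminate the primary bromide; the phenol must be capped because a free phenoxide para to the bromoethyl chain would consume the bromide in the basic key step.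

Step 4
Reactants: 3 1-iodo-4-methoxy-2-(methoxymethoxy)benzene; 5 1-(2-bromoethyl)-4-(methoxymethoxy)benzene; 6 (4-chloro-2-fluorophenyl)boronic acid
Product: 7 4'-chloro-2'-fluoro-4-methoxy-2-(methoxymethoxy)-6-{2-[4-(methoxymethoxy)phenyl]ethyl}-1,1'-biphenyl
Conditions: Pd(OAc)2 (10 mol%), tri(2-furyl)phosphine (22 mol%), norbornene (2 equiv), K2CO3 (4 equiv), 5 (2.5 equiv), 6 (1.5 equiv), DMF, 70 °C
Reagents that add atoms: none
Why: Zerovalent palladium inserts into the C–I bond of 3, norbornene adds across the aryl–palladium bond, and the only free ortho C–H (the future C1) is palladated to a five-membered aryl–norbornyl palladacycle. Oxidative addition of the primary bromide 5 gives tetravalent palladium, and reductive elimination forms the aryl–CH2 bond. Both ortho positions are then filled, so norbornene is expelled by β-carbon elimination, and the hindered divalent arylpalladium halide is intercepted by Suzuki–Miyaura transmetalation with 6 and reductive elimination to the C9b–C9a biaryl bond. The closest known reaction type is the Catellani ortho-alkylation/ipso-Suzuki coupling of ortho-substituted aryl iodides with primary alkyl bromides and arylboronic acids; no ring is closed and no stereocentre is formed. Site selectivity is secured by the substrate, which has a single free ortho C–H, and the order of events by the fact that norbornene can leave only once that position is alkylated. The MOM ether provides the required ortho substituent without offering the palladium an aryl C–H for cyclisation, and the C–Cl and C–F bonds of 6 are inert to the catalyst at this temperature. Dehydrobromination of 5 is held back by the mild carbonate and the moderate temperature and is covered by an excess of 5, while an excess of 6 covers protodeboronation and speeds the terminating transmetalation.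

Step 5
Reactants: 7 4'-chloro-2'-fluoro-4-methoxy-2-(methoxymethoxy)-6-{2-[4-(methoxymethoxy)phenyl]ethyl}-1,1'-biphenyl
Product: 8 4'-chloro-2'-fluoro-6-[2-(4-hydroxyphenyl)ethyl]-4-methoxy-1,1'-biphenyl-2-ol
Conditions: aq. HCl (3 M), MeOH/THF, 50 °C
Reagents that add atoms: none
Why: Acid-catalysed methanolysis of the two aryl MOM acetals (transacetalisation to dimethoxymethane) frees both phenols in one operation; the aryl methyl ether and the C–F and C–Cl bonds are inert to dilute acid.

Step 6
Reactants: 8 4'-chloro-2'-fluoro-6-[2-(4-hydroxyphenyl)ethyl]-4-methoxy-1,1'-biphenyl-2-ol
Product: 9 4-[2-(7-chloro-3-methoxydibenzo[b,d]furan-1-yl)ethyl]phenol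
Conditions: K2CO3 (3 equiv), NMP, 150 °C, argon
Reagents that add atoms: none
Why: Intramolecular nucleophilic aromatic substitution: the phenoxide next to the biaryl bond attacks the fluorine-bearing carbon of ring B and fluoride leaves, closing the five-membered furan ring as in the standard dibenzofuran synthesis from 2'-fluorobiphenyl-2-ols. The ring D phenoxide has no fluoride within reach, bimolecular displacement at an unactivated aryl fluoride is far slower, and the chlorine, meta to the site of attack, is not displaced.

Step 7
Reactants: 9 4-[2-(7-chloro-3-methoxydibenzo[b,d]furan-1-yl)ethyl]phenol; 10 3-bromo-4-methoxybenzaldehyde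
Product: 11 3-{4-[2-(7-chloro-3-methoxydibenzo[b,d]furan-1-yl)ethyl]phenoxy}-4-methoxybenzaldehyde
Conditions: CuI (20 mol%), N,N-dimethylglycine hydrochloride (60 mol%), Cs2CO3 (2.5 equiv), 10 (1.5 equiv), 1,4-dioxane, 100 °C
Reagents that add atoms: none
Why: Ullmann-type copper-catalysed diaryl ether synthesis; the amino-acid ligand lets CuI couple the phenoxide of 9 with the aryl bromide of 10 at about 100 °C, where the aryl chloride at C7 is inert to copper and the aldehyde is tolerated because the tertiary-amine ligand cannot condense with it. The bromine of 10 sits ortho to the methoxy group, which places the ether oxygen at C3 of ring C next to the masked C4 hydroxyl.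

Step 8
Reactants: 11 3-{4-[2-(7-chloro-3-methoxydibenzo[b,d]furan-1-yl)ethyl]phenoxy}-4-methoxybenzaldehyde
Product: 12 7-chloro-1-{2-[4-(5-ethenyl-2-methoxyphenoxy)phenyl]ethyl}-3-methoxydibenzo[b,d]furan
Conditions: Ph3PCH3Br, KOtBu, THF, 0 °C to rt
Reagents that add atoms: methyltriphenylphosphonium bromide, C[P+](c1ccccc1)(c1ccccc1)c1ccccc1.[Br-]
Why: Wittig methylenation of the aryl aldehyde with the non-stabilised ylide; the aldehyde is the only electrophile present and the new olefin is terminal, so no question of geometry arises.

Step 9
Reactants: 12 7-chloro-1-{2-[4-(5-ethenyl-2-methoxyphenoxy)phenyl]ethyl}-3-methoxydibenzo[b,d]furan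
Product: 14 asterelin A di-O-methyl ether, via primary alkylborane 13 (not isolated)
Conditions: 9-BBN (1.5 equiv), THF, 0 °C to rt; then syringe-pump addition to Pd(OAc)2 (10 mol%), SPhos (2-dicyclohexylphosphino-2',6'-dimethoxybiphenyl, 20 mol%), K3PO4 (3 equiv), THF/H2O, 70 °C, final concentration about 2 mM
Reagents that add atoms: none
Why: Anti-Markovnikov hydroboration of the styrene with the bulky dialkylborane places boron on the terminal carbon; the B-alkyl Suzuki–Miyaura coupling then joins this sp3 carbon to C7 by oxidative addition of zerovalent palladium, made electron-rich by the dialkylbiarylphosphine, into the C–Cl bond, base-assisted transmetalation and reductive elimination. Slow addition at high dilution favours the 18-membered ring over oligomers, and the second CH2CH2 bridge arrives already saturated.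

Step 10
Reactants: 14 asterelin A di-O-methyl ether
Product: 15 asterelin A
Conditions: BBr3 (6 equiv), CH2Cl2, −78 °C to rt; then H2O
Reagents that add atoms: none
Why: Lewis-acid demethylation: BBr3 coordinates each aryl methyl ether oxygen and bromide removes the methyl group by SN2 attack, while the diaryl ether and furan C–O bonds, which offer only sp2 carbons, are not cleaved; hydrolysis of the aryl borates on work-up releases both phenols.

## Compound list

1 | 3-methoxyphenol | COc1cccc(O)c1 | starting material
2 | 2-iodo-5-methoxyphenol | COc1ccc(I)c(O)c1 | intermediate
3 | 1-iodo-4-methoxy-2-(methoxymethoxy)benzene | COCOc1cc(OC)ccc1I | intermediate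
4 | 4-(2-bromoethyl)phenol | Oc1ccc(CCBr)cc1 | starting material
5 | 1-(2-bromoethyl)-4-(methoxymethoxy)benzene | COCOc1ccc(CCBr)cc1 | intermediate
6 | (4-chloro-2-fluorophenyl)boronic acid | OB(O)c1ccc(Cl)cc1F | starting material
7 | 4'-chloro-2'-fluoro-4-methoxy-2-(methoxymethoxy)-6-{2-[4-(methoxymethoxy)phenyl]ethyl}-1,1'-biphenyl | COCOc1cc(OC)cc(CCc2ccc(OCOC)cc2)c1-c1ccc(Cl)cc1F | intermediate
8 | 4'-chloro-2'-fluoro-6-[2-(4-hydroxyphenyl)ethyl]-4-methoxy-1,1'-biphenyl-2-ol | COc1cc(O)c(-c2ccc(Cl)cc2F)c(CCc2ccc(O)cc2)c1 | intermediate
9 | 4-[2-(7-chloro-3-methoxydibenzo[b,d]furan-1-yl)ethyl]phenol | COc1cc(CCc2ccc(O)cc2)c2c(c1)oc1cc(Cl)ccc12 | intermediate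
10 | 3-bromo-4-methoxybenzaldehyde | COc1ccc(C=O)cc1Br | starting material
11 | 3-{4-[2-(7-chloro-3-methoxydibenzo[b,d]furan-1-yl)ethyl]phenoxy}-4-methoxybenzaldehyde | COc1cc(CCc2ccc(Oc3cc(C=O)ccc3OC)cc2)c2c(c1)oc1cc(Cl)ccc12 | intermediate
12 | 7-chloro-1-{2-[4-(5-ethenyl-2-methoxyphenoxy)phenyl]ethyl}-3-methoxydibenzo[b,d]furan | COc1cc(CCc2ccc(Oc3cc(C=C)ccc3OC)cc2)c2c(c1)oc1cc(Cl)ccc12 | intermediate
13 | 9-{2-[3-(4-{2-[7-chloro-3-methoxydibenzo[b,d]furan-1-yl]ethyl}phenoxy)-4-methoxyphenyl]ethyl}-9-borabicyclo[3.3.1]nonane | COc1cc(CCc2ccc(Oc3cc(CCB4C5CCCC4CCC5)ccc3OC)cc2)c2c(c1)oc1cc(Cl)ccc12 | intermediate (not isolated)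
14 | asterelin A di-O-methyl ether (the macrocycle of 15 with OCH3 at C3 of the dibenzofuran and at C4 of ring C) | COc1cc2c3c(c1)oc1cc(ccc13)CCc1ccc(OC)c(c1)Oc1ccc(cc1)CC2 | intermediate
15 | asterelin A (dibenzofuran-3-ol bridged from C1 by CH2CH2 to the para-phenylene ring D, ring D oxygen on C3 of the 4-hydroxyphenyl ring C, ring C C1 bridged by CH2CH2 to C7) | Oc1cc2c3c(c1)oc1cc(ccc13)CCc1ccc(O)c(c1)Oc1ccc(cc1)CC2 | target

## Step count and least certain steps

Total: 10 steps. Longest linear sequence: 9 steps (1, 2, 3, 7, 8, 9, 11, 12, 14, 15 in this order).

**Key step, step 4.** Three processes are the most likely to divert the reaction: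
- base-induced dehydrobromination of 5, whose styrene can then terminate the sequence in a Heck reaction;
- premature Suzuki coupling of the arylpalladium iodide with 6, before norbornene insertion and C–H alkylation;
- intramolecular C–H arylation of ring D by the hindered arylpalladium intermediate when transmetalation with the ortho-fluoro boronic acid is slow.

All three stem from the need for three components to react in a fixed order at one metal centre. The fallback gives up the domino reaction and starts from a benzaldehyde that already holds the C1 carbon. It sets out from 6 and comes back to the route at 9: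
- Suzuki–Miyaura coupling of 6 with purchased 2-bromo-3,5-dimethoxybenzaldehyde (PdCl2(dppf), K3PO4, dioxane/H2O, 90 °C) should give 4'-chloro-2'-fluoro-4,6-dimethoxy-1,1'-biphenyl-2-carbaldehyde F1.
- BBr3 in CH2Cl2 would demethylate it to 4'-chloro-2'-fluoro-4,6-dihydroxy-1,1'-biphenyl-2-carbaldehyde F2.
- With K2CO3 in DMF at 120 °C only the hydroxyl next to the biaryl bond can reach the fluoride, which gives 7-chloro-3-hydroxydibenzo[b,d]furan-1-carbaldehyde F3.
- MeI and K2CO3 cap the remaining phenol as 7-chloro-3-methoxydibenzo[b,d]furan-1-carbaldehyde F4.
- Wittig olefination with (4-hydroxybenzyl)triphenylphosphonium bromide and two equivalents of KOtBu gives 4-[(E)-2-(7-chloro-3-methoxydibenzo[b,d]furan-1-yl)ethenyl]phenol F5 (E isomer drawn; either isomer serves).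
- Hydrogenation of the olefin over sulfided Pt on carbon, which spares the aryl chloride, gives 9.

**Step 9.** Intermolecular coupling to dimers and oligomers, slow oxidative addition at the electron-rich aryl chloride, and loss of the alkylborane by protodeboronation during the long addition may each erode the ring closure; the strain of bridging C1 and C7 of the rigid dibenzofuran makes the closure slower than in flexible systems. The fallback closes the same bridge by olefin metathesis. It sets out from 12 and returns at 14:
- Suzuki–Miyaura vinylation of the aryl chloride with potassium vinyltrifluoroborate (Pd(OAc)2, SPhos, Cs2CO3, THF/H2O, 80 °C) gives 7-ethenyl-1-{2-[4-(5-ethenyl-2-methoxyphenoxy)phenyl]ethyl}-3-methoxydibenzo[b,d]furan F6.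
- Ring-closing metathesis with the second-generation Grubbs catalyst in toluene at high dilution and 80 °C closes the macrocycle, with loss of ethene, to the cyclic stilbene analogue of 14 (CH=CH in place of the C7 bridge) F7 (Z isomer drawn; either geometry serves).
- Hydrogenation over Pd on carbon in EtOAc saturates the bridge to give 14.

**Step 7.** Slow C–O bond formation at the hindered ortho-methoxy bromide may allow reductive loss of bromine from 10 and base-induced degradation of the aldehyde at 100 °C. The fallback replaces the halide partner by a boron partner under oxidative conditions at room temperature. It sets out from 9 and returns at 11: Chan–Lam coupling of 9 with purchased (5-formyl-2-methoxyphenyl)boronic acid (Cu(OAc)2, pyridine, 4 Å molecular sieves, CH2Cl2, air, rt) gives 11 directly, and no new compound is made.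

**Step 6.** Displacement of an unactivated fluoride needs prolonged heating, during which the second, free phenoxide of ring D may undergo oxidative degradation or slow intermolecular O-arylation. The fallback keeps that phenol masked during furan closure by orthogonal protection. It sets out from 4 and returns at 9:
- Benzylation of 4 (BnBr, K2CO3, acetone, reflux) gives 1-(benzyloxy)-4-(2-bromoethyl)benzene F8.
- The conditions of step 4 applied to 3, F8 and 6 give 6-{2-[4-(benzyloxy)phenyl]ethyl}-4'-chloro-2'-fluoro-4-methoxy-2-(methoxymethoxy)-1,1'-biphenyl F9.
- Aqueous HCl in MeOH/THF frees only the hydroxyl next to the biaryl bond, giving 6-{2-[4-(benzyloxy)phenyl]ethyl}-4'-chloro-2'-fluoro-4-methoxy-1,1'-biphenyl-2-ol F10.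
- K2CO3 in NMP at 150 °C closes the furan to 1-{2-[4-(benzyloxy)phenyl]ethyl}-7-chloro-3-methoxydibenzo[b,d]furan F11.
- BCl3 with pentamethylbenzene in CH2Cl2 at −78 °C removes the benzyl group without touching the methyl ether or the chlorine and gives 9.

## Further compounds

F1 | step 4 | 4'-chloro-2'-fluoro-4,6-dimethoxy-1,1'-biphenyl-2-carbaldehyde | COc1cc(C=O)c(-c2ccc(Cl)cc2F)c(OC)c1
F2 | step 4 | 4'-chloro-2'-fluoro-4,6-dihydroxy-1,1'-biphenyl-2-carbaldehyde | Oc1cc(C=O)c(-c2ccc(Cl)cc2F)c(O)c1
F3 | step 4 | 7-chloro-3-hydroxydibenzo[b,d]furan-1-carbaldehyde | Oc1cc(C=O)c2c(c1)oc1cc(Cl)ccc12
F4 | step 4 | 7-chloro-3-methoxydibenzo[b,d]furan-1-carbaldehyde | COc1cc(C=O)c2c(c1)oc1cc(Cl)ccc12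
F5 | step 4 | 4-[(E)-2-(7-chloro-3-methoxydibenzo[b,d]furan-1-yl)ethenyl]phenol | COc1cc(/C=C/c2ccc(O)cc2)c2c(c1)oc1cc(Cl)ccc12
F6 | step 9 | 7-ethenyl-1-{2-[4-(5-ethenyl-2-methoxyphenoxy)phenyl]ethyl}-3-methoxydibenzo[b,d]furan | COc1cc(CCc2ccc(Oc3cc(C=C)ccc3OC)cc2)c2c(c1)oc1cc(C=C)ccc12
F7 | step 9 | cyclic stilbene analogue of 14 with a (Z)-CH=CH bridge between C7 of the dibenzofuran and C1 of ring C | COc1cc2c3c(c1)oc1cc(ccc13)/C=C\c1ccc(OC)c(c1)Oc1ccc(cc1)CC2
F0 | step 7 | none | none
F8 | step 6 | 1-(benzyloxy)-4-(2-bromoethyl)benzene | BrCCc1ccc(OCc2ccccc2)cc1
F9 | step 6 | 6-{2-[4-(benzyloxy)phenyl]ethyl}-4'-chloro-2'-fluoro-4-methoxy-2-(methoxymethoxy)-1,1'-biphenyl | COCOc1cc(OC)cc(CCc2ccc(OCc3ccccc3)cc2)c1-c1ccc(Cl)cc1F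
F10 | step 6 | 6-{2-[4-(benzyloxy)phenyl]ethyl}-4'-chloro-2'-fluoro-4-methoxy-1,1'-biphenyl-2-ol | COc1cc(O)c(-c2ccc(Cl)cc2F)c(CCc2ccc(OCc3ccccc3)cc2)c1
F11 | step 6 | 1-{2-[4-(benzyloxy)phenyl]ethyl}-7-chloro-3-methoxydibenzo[b,d]furan | COc1cc(CCc2ccc(OCc3ccccc3)cc2)c2c(c1)oc1cc(Cl)ccc12
A1 | alternative 1 | asterelin A 3-O-methyl ether with bromine ortho to the ring C hydroxyl and two chlorines ortho to the ether oxygen on ring D | COc1cc2c3c(c1)oc1cc(ccc13)CCc1cc(Br)c(O)c(c1)Oc1c(Cl)cc(cc1Cl)CC2
A2 | alternative 1 | 2,6-dibromo-4-(2-{9-[2-(3,5-dichloro-4-hydroxyphenyl)ethyl]-7-methoxydibenzo[b,d]furan-3-yl}ethyl)phenol | COc1cc(CCc2cc(Cl)c(O)c(Cl)c2)c2c(c1)oc1cc(CCc3cc(Br)c(O)c(Br)c3)ccc12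
A3 | alternative 2 | trans-4-(4-bromo-2-fluorophenyl)-5-{2-[4-(benzyloxy)phenyl]ethyl}cyclohexane-1,3-dione (racemic, one enantiomer drawn) | O=C1CC(=O)[C@@H](c2ccc(Br)cc2F)[C@H](CCc2ccc(OCc3ccccc3)cc2)C1
A4 | alternative 2 | methyl (4-bromo-2-fluorophenyl)acetate | COC(=O)Cc1ccc(Br)cc1F
A5 | alternative 2 | (E)-6-[4-(benzyloxy)phenyl]hex-3-en-2-one | CC(=O)/C=C/CCc1ccc(OCc2ccccc2)cc1
A6 | alternative 3 | 1-{2-[4-(benzyloxy)phenyl]ethyl}-7-chloro-3-(4,4,5,5-tetramethyl-1,3,2-dioxaborolan-2-yl)dibenzo[b,d]furan | Clc1ccc2c(c1)oc1cc(B3OC(C)(C)C(C)(C)O3)cc(CCc3ccc(OCc4ccccc4)cc3)c12
A7 | alternative 3 | 1-{4-[4-(benzyloxy)phenyl]but-1-yn-1-yl}-4-chloro-2-(ethynyloxy)benzene | C#COc1cc(Cl)ccc1C#CCCc1ccc(OCc2ccccc2)cc1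
A8 | alternative 3 | 2-ethynyl-4,4,5,5-tetramethyl-1,3,2-dioxaborolane | C#CB1OC(C)(C)C(C)(C)O1
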